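**Remark on the chemistry:** ring atoms are numbered as in isochroman-1-one (C1 carbonyl, O2, C3, C4, C4a, C5–C8, C8a). The stereocentre C3 of the target is R by CIP analysis (O2 > C4 > chain CH2 > H). All reagents written over the arrows are taken to be commercial.

## The problem

Target 15 is (R)-8-hydroxy-3-(11-hydroxyundecyl)-6-methoxyisochroman-1-one. Benzene ring A (C4a, C5–C8, C8a) is fused to δ-lactone ring B (C1, O2, C3, C4, C4a, C8a), and C3 carries an unbranched eleven-carbon chain ending in a primary alcohol. Ring A bears a methyl ether at C6 and a free phenol at C8, peri to the C1 carbonyl, so the two oxygens of a resorcinol unit must end up differentiated. The only stereocentre is C3, a secondary carbinol carbon between two methylene groups. Nothing in the molecule can induce it and it controls nothing else, so it has to be bought or set by a reagent and then left undisturbed. The lactone is open to hydroxide, hydride and organometallic reagents. Ring A is electron-rich enough to suffer further electrophilic substitution at C5 and C7 and overoxidation. The C6 methyl ether must survive whatever frees the C8 phenol, and the primary alcohol needs a mask that tolerates Grignard reagents, a Lewis acid and an oxidant. The enabling feature is that C1 is a single carbon between O2 and C8a, and C8a lies ortho to the C8 oxygen and para to the C6 oxygen. Removing C1 leaves a 3,5-dioxygenated phenyl ring whose two positions flanking the side chain are equivalent, so a one-carbon electrophile tethered to O2 can close ring B at the most nucleophilic reachable carbon with no regiochemical question. The cost is that C1 arrives as CH2, which is tolerable because it is the one position that is both benzylic and α to oxygen.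

## Retrosynthesis

**15 ⇒ 14.** The O–CH3 bond at C8 and the O–CH2Ph bond at the chain terminus are cut. Only the C8 methoxy group can chelate a boron Lewis acid together with the C1 carbonyl, so the two methyl ethers of a symmetric precursor can be told apart at the very end. A benzyl ether is chosen for the primary alcohol because the same boron trihalide cleaves it, so one operation unmasks both hydroxyl groups. A silyl ether would need a separate fluoride step and is less secure under the Lewis acid of the ring closure. Lactone 14 has no free hydroxyl group. The forward step must leave the C6 methyl ether and the lactone intact.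

**14 ⇒ 13 ⇒ 12.** No skeletal bond is cut; C1 is taken back from carbonyl through lactol 13 to the methylene of isochroman 12. In 12, C1 is benzylic, α to O2, and attached to a ring carbon that has methoxy groups ortho and para, so hydride abstraction there is far easier than at C4 or at the O-benzyl methylene. Going through the lactol allows a neutral second oxidation, where a one-step chromium or permanganate oxidation would endanger the benzyl ether and ring A. The precursor loses the carbonyl but keeps every atom of the skeleton.

**12 ⇒ 9 + 10.** Bonds O2–C1 and C1–C8a are cut, opening ring B and removing C1 as dimethoxymethane 10. A single cut of C1–C8a at the carboxyl level would need prior halogenation of the arene. A cut of C3–C4 (benzylic anion plus aldehyde) would create C3 without control. The chosen cut returns to alcohol 9, whose arene is symmetric and whose stereocentre is already in place. The forward reaction must be an electrophilic closure that attacks only the carbon ortho to the side chain and leaves C3 untouched.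

**9 ⇒ 6 + 7.** Bond C4–C4a is cut, giving (R)-epoxide 6 and 1-bromo-3,5-dimethoxybenzene 7, joined by way of arylmagnesium bromide 8. This makes the aryl part a commodity and places the stereocentre in a small terminal epoxide. A ketone reduction at C3 is the neighbouring option, but the two flanking methylene groups are too alike for reliable facial discrimination. The forward step needs attack at the unsubstituted epoxide carbon only.

**6 ⇒ 5 ⇒ 2 + 3.** The epoxide is traced to chlorohydrin 5, and the bond between the first and second chain carbons is cut to give Grignard reagent 4 (from bromide 2) and (R)-epichlorohydrin 3. Epichlorohydrin supplies C4, C3 and the first chain carbon with the correct configuration from the chiral pool. The opposite order (aryl first, with the S enantiomer) is equivalent; the order chosen uses the cheap aryl Grignard reagent in excess at the later coupling. The forward step must open the epoxide and must not displace chloride, since direct displacement would lead to the enantiomer.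

**2 ⇒ 1.** The O–benzyl bond is cut, leaving 10-bromodecan-1-ol 1. Benzylation must avoid alkoxide formation, which would trigger self-alkylation of the bromo alcohol.

## Roads not taken

**Alternative 1:** This cuts C4a–C4 and C8a–C1 together. Fluoride releases the aryne from 3,5-dimethoxy-2-(trimethylsilyl)phenyl triflate A1, and dimethyl malonate A2 inserts across it to give homophthalate diester A3. The methoxy group next to the aryne directs the carbon nucleophile to the distal carbon, so the benzoate ends up beside the future C8 oxygen.
- Merits: the C1 carbon arrives at the carboxyl oxidation level, so no benzylic oxidation of an electron-rich ring is needed. In that respect it is better than the chosen plan.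
- Weak points: no ring is closed and C3 is not addressed. After A3 the aliphatic ester must be differentiated, the C11 chain attached and the C3 carbinol set with absolute control next to two similar methylene groups. A1 itself needs several steps.
- Comparison: against the oxidation-level advantage, the chosen plan offers a stereocentre bought in enantiopure form, a ring closure that forms both bonds to C1 at once, and a clearly shorter sequence.

**Alternative 2:** This cuts C4a–C8a, so ring A itself is built. Diketo-dioxinone A4 cyclises under mild base and then acid (aldol closure, dehydration, enolisation) to resorcylate A5, with the dioxinone intact.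
- Merits: the two phenolic oxygens are differentiated from the outset. The future C8 oxygen is locked in the dioxinone and the future C6 oxygen is the only free phenol for methylation. Later attack of the C3 hydroxyl on the dioxinone closes the lactone and frees the C8 phenol without a demethylation step. On phenol differentiation and oxidation level this route is superior.
- Weak points: A4 requires an enantiopure β-silyloxy acyl fragment of fourteen carbons, which needs its own asymmetric step. The β-silyloxy triketone system is prone to elimination and premature cyclisation. The sequence is longer and passes through more sensitive intermediates.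
- Comparison: the chosen plan relies instead on a chelation-controlled demethylation that is dependable for a peri methoxy group, on robust intermediates, and on a chiral-pool stereocentre.

**Alternative 3:** This cuts C4a–C4 and O2–C3. [Cp*RhCl2]2 (trivalent rhodium) activates the single ortho C–H bond of 2,4-dimethoxybenzoic acid A6. Carbene transfer from sulfoxonium ylide A7 and cyclodehydration give isocoumarin A8, whose C3=C4 bond is then hydrogenated enantioselectively.
- Merits: it is the shortest and most convergent option. The acid is commercial, only one ortho position is free, and C1 is already a carbonyl. In step economy it is better than the chosen plan.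
- Weak points: the only stereocentre depends on asymmetric hydrogenation of an enol lactone bearing a long unbranched alkyl group, where facial discrimination is least certain. The product is unlikely to crystallise well enough to upgrade its enantiopurity.
- Comparison: the chosen plan is about two steps longer, but its absolute configuration is fixed by a purchased building block and never touched again.

Key step: step 5

## Route

Step 1
Reactants: 1 10-bromodecan-1-ol
Product: 2 benzyl 10-bromodecyl ether, {[(10-bromodecyl)oxy]methyl}benzene
Conditions: BnOC(=NH)CCl3, TfOH (cat.), CH2Cl2/cyclohexane, 0 °C → rt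
Reagents that add atoms: benzyl 2,2,2-trichloroacetimidate, N=C(OCc1ccccc1)C(Cl)(Cl)Cl
Why: Acid-catalysed O-benzylation with a trichloroacetimidate donor; no alkoxide is generated, so the primary bromide is not displaced in a competing Williamson reaction.

Step 2
Reactants: 2 benzyl 10-bromodecyl ether; 3 (R)-epichlorohydrin
Product: 5 (R)-13-(benzyloxy)-1-chlorotridecan-2-ol, via Grignard reagent 4 (not isolated)
Conditions: 2, Mg, I2 (cat.), THF, 40 °C; then CuI (10 mol %), 3, THF, −40 → −20 °C; aq NH4Cl
Reagents that add atoms: none
Why: Copper-catalysed Grignard opening of the epoxide at its unsubstituted carbon (SN2); no bond to the stereocentre is broken, and the descriptor stays R because CH2Cl still outranks the new alkyl branch.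

Step 3
Reactants: 5 (R)-13-(benzyloxy)-1-chlorotridecan-2-ol
Product: 6 (R)-2-[11-(benzyloxy)undecyl]oxirane
Conditions: K2CO3, MeOH, rt
Reagents that add atoms: none
Why: Intramolecular Williamson etherification (3-exo-tet) of the chlorohydrin; the C–O bond at the stereocentre is retained, so the configuration from 3 is carried into the epoxide unchanged.

Step 4
Reactants: 6 (R)-2-[11-(benzyloxy)undecyl]oxirane; 7 1-bromo-3,5-dimethoxybenzene
Product: 9 (R)-13-(benzyloxy)-1-(3,5-dimethoxyphenyl)tridecan-2-ol, via arylmagnesium bromide 8 (not isolated)
Conditions: 7, Mg, THF, reflux; then CuI (10 mol %), 6, THF, −30 → 0 °C; aq NH4Cl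
Reagents that add atoms: none
Why: Copper-catalysed aryl Grignard opening of a terminal epoxide at the CH2 carbon, forming C4–C4a; the carbinol centre is not involved and remains R (the arylmethyl branch now outranks the chain).

Step 5
Reactants: 9 (R)-13-(benzyloxy)-1-(3,5-dimethoxyphenyl)tridecan-2-ol; 10 dimethoxymethane
Product: 12 (R)-3-[11-(benzyloxy)undecyl]-6,8-dimethoxyisochroman, via methoxymethyl ether 11 (not isolated)
Conditions: CH2(OMe)2, BF3·OEt2, CH2Cl2, 0 °C → rt
Reagents that add atoms: none
Why: Oxa-Pictet–Spengler cyclisation: the Lewis acid exchanges one methoxy group of 10 for the C3 hydroxyl of 9 to give methoxymethyl ether 11 (bond O2–C1), a second ionisation expels methanol to leave an O-alkyl oxocarbenium ion, and its CH2 carbon is attacked by the ring carbon ortho to the side chain (bond C1–C8a) before proton loss restores the arene. The closest known reaction type is the cyclisation of electron-rich 2-arylethanols with formaldehyde acetals to isochromans. Ring B closes in a 6-endo-trig Friedel–Crafts mode, since both atoms of the C1=O2 cation lie inside the new six-membered ring. No stereocentre is formed; C3 is a non-benzylic secondary carbinol that cannot ionise under these conditions, so its R configuration is carried through. The step needs only site selectivity on the arene: the attacking carbon is ortho to one methoxy group and para to the other, its twin across the side chain is identical by symmetry, and the carbon between the two methoxy groups cannot be reached through a six-membered transition state. The benzyl ether is inert to BF3·OEt2 at this temperature and its unactivated phenyl ring does not compete as a nucleophile.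

Step 6
Reactants: 12 (R)-3-[11-(benzyloxy)undecyl]-6,8-dimethoxyisochroman
Product: 13 (3R)-3-[11-(benzyloxy)undecyl]-6,8-dimethoxyisochroman-1-ol (both C1 epimers)
Conditions: DDQ, CH2Cl2/H2O (10:1), 0 °C → rt
Reagents that add atoms: water, O
Why: Oxidative C–H functionalisation by hydride abstraction: DDQ removes hydride from C1, the only carbon that is benzylic, α to oxygen and conjugated to ortho and para methoxy groups, and water captures the cation as the lactol; C4 and the O-benzyl methylene lack this activation, and any further oxidation of 13 would lead only to lactone 14.

Step 7
Reactants: 13 (3R)-3-[11-(benzyloxy)undecyl]-6,8-dimethoxyisochroman-1-ol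
Product: 14 (R)-3-[11-(benzyloxy)undecyl]-6,8-dimethoxyisochroman-1-one
Conditions: Ag2CO3 on Celite, toluene, reflux
Reagents that add atoms: none
Why: Fétizon oxidation of a lactol to the lactone under neutral heterogeneous conditions, which spare the benzyl ether and the electron-rich arene and do not involve C3.

Step 8
Reactants: 14 (R)-3-[11-(benzyloxy)undecyl]-6,8-dimethoxyisochroman-1-one
Product: 15 (R)-8-hydroxy-3-(11-hydroxyundecyl)-6-methoxyisochroman-1-one
Conditions: BCl3, C6HMe5, CH2Cl2, −78 → 0 °C; then aq NaHCO3
Reagents that add atoms: none
Why: Lewis-acid ether cleavage: BCl3 chelates the C1 carbonyl and the peri C8 methoxy group so that chloride removes only that methyl group, while the unchelated C6 methyl ether stays; the same reagent cleaves the primary benzyl ether, and pentamethylbenzene traps the benzyl cation so that ring A is not benzylated.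

## Compound list

1 | 10-bromodecan-1-ol | OCCCCCCCCCCBr | starting material
2 | benzyl 10-bromodecyl ether | BrCCCCCCCCCCOCc1ccccc1 | intermediate
3 | (R)-epichlorohydrin | ClC[C@H]1CO1 | starting material
4 | [10-(benzyloxy)decyl]magnesium bromide | Br[Mg]CCCCCCCCCCOCc1ccccc1 | intermediate
5 | (R)-13-(benzyloxy)-1-chlorotridecan-2-ol | ClC[C@H](O)CCCCCCCCCCCOCc1ccccc1 | intermediate
6 | (R)-2-[11-(benzyloxy)undecyl]oxirane | O1C[C@H]1CCCCCCCCCCCOCc2ccccc2 | intermediate
7 | 1-bromo-3,5-dimethoxybenzene | COc1cc(Br)cc(OC)c1 | starting material
8 | 3,5-dimethoxyphenylmagnesium bromide | COc1cc(OC)cc([Mg]Br)c1 | intermediate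
9 | (R)-13-(benzyloxy)-1-(3,5-dimethoxyphenyl)tridecan-2-ol | COc1cc(OC)cc(C[C@@H](CCCCCCCCCCCOCc2ccccc2)O)c1 | intermediate
10 | dimethoxymethane | COCOC | starting material
11 | (R)-1-[13-(benzyloxy)-2-(methoxymethoxy)tridecyl]-3,5-dimethoxybenzene | COc1cc(OC)cc(C[C@@H](CCCCCCCCCCCOCc2ccccc2)OCOC)c1 | intermediate
12 | (R)-3-[11-(benzyloxy)undecyl]-6,8-dimethoxyisochroman | COc1cc(OC)c2c(c1)C[C@@H](CCCCCCCCCCCOCc3ccccc3)OC2 | intermediate
13 | (3R)-3-[11-(benzyloxy)undecyl]-6,8-dimethoxyisochroman-1-ol (C1 epimers) | COc1cc(OC)c2c(c1)C[C@@H](CCCCCCCCCCCOCc3ccccc3)OC2O | intermediate
14 | (R)-3-[11-(benzyloxy)undecyl]-6,8-dimethoxyisochroman-1-one | COc1cc(OC)c2c(c1)C[C@@H](CCCCCCCCCCCOCc3ccccc3)OC2=O | intermediate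
15 | (R)-8-hydroxy-3-(11-hydroxyundecyl)-6-methoxyisochroman-1-one | COc1cc(O)c2c(c1)C[C@@H](CCCCCCCCCCCO)OC2=O | target

## Step count and risk

Total step count: 8. Longest linear sequence: 8 steps (1 → 15); the aryl Grignard reagent is made in the flask of step 4.

**Step 5 (key step).** The most likely failure is over-reaction of the very electron-rich ring. After closure, C5 and C7 of 12 are still nucleophilic, so a second formaldehyde-derived cation could methoxymethylate the product or bridge two molecules as a diarylmethane. Intermolecular attack before ring closure is the related problem at high concentration. Fallback: the ring carbon is introduced by formylation instead of acetal chemistry. Alcohol 9 is acetylated (Ac2O, pyridine) to (R)-13-(benzyloxy)-1-(3,5-dimethoxyphenyl)tridecan-2-yl acetate F1. Vilsmeier–Haack formylation (POCl3, DMF) ortho to the side chain should give (R)-13-(benzyloxy)-1-(2-formyl-3,5-dimethoxyphenyl)tridecan-2-yl acetate F2. K2CO3 in MeOH removes the acetate, and the hydroxy aldehyde closes to lactol 13, where the route is rejoined.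

**Step 6.** The C1 cation may be captured by lactol 13 already formed, or by its open hydroxy aldehyde form, instead of by water, giving bis-acetal dimers. Slow oxidation at the O-benzyl methylene is also possible if excess oxidant is used. Fallback: C1 is brought in at the carboxyl level by carbonylation. Alcohol 9 is brominated with NBS in MeCN at 0 °C, para to one methoxy group and ortho to the side chain, to give (R)-13-(benzyloxy)-1-(2-bromo-3,5-dimethoxyphenyl)tridecan-2-ol F3. Carbonylative lactonisation (CO, Pd(OAc)2, Xantphos, K2CO3, toluene, 100 °C) then leads directly to lactone 14.

**Step 8.** Benzyl transfer to C5 or C7 of the freed phenol ring may compete with capture by the scavenger. Alternatively, debenzylation may be incomplete at temperatures low enough to keep the C6 methyl ether. Fallback: the two deprotections are separated. Hydrogenolysis of 14 (H2, Pd/C, EtOAc) gives (R)-3-(11-hydroxyundecyl)-6,8-dimethoxyisochroman-1-one F4. A small excess of BCl3 at −78 °C then performs only the chelation-controlled demethylation to 15.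

**Step 2.** Enantiopurity may erode. Bromide from the Schlenk equilibrium can open epichlorohydrin to a dihalo alkoxide that re-closes in either sense, and direct displacement of chloride by the organocopper species leads to the enantiomeric epoxide. Fallback: the configuration is set by hydrolytic kinetic resolution. Bromide 2 is coupled with allylmagnesium bromide (Li2CuCl4 cat., THF) to [(tridec-12-en-1-yloxy)methyl]benzene F5. Epoxidation with mCPBA gives racemic 2-[11-(benzyloxy)undecyl]oxirane F6. Resolution with (R,R)-(salen)Co(OAc) (trivalent cobalt) and 0.55 equiv of water should leave (R)-epoxide 6, separated from the diol by chromatography.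

## Further compounds

F1 | step 5 | (R)-13-(benzyloxy)-1-(3,5-dimethoxyphenyl)tridecan-2-yl acetate | COc1cc(OC)cc(C[C@@H](CCCCCCCCCCCOCc2ccccc2)OC(C)=O)c1
F2 | step 5 | (R)-13-(benzyloxy)-1-(2-formyl-3,5-dimethoxyphenyl)tridecan-2-yl acetate | COc1cc(OC)c(C=O)c(C[C@@H](CCCCCCCCCCCOCc2ccccc2)OC(C)=O)c1
F3 | step 6 | (R)-13-(benzyloxy)-1-(2-bromo-3,5-dimethoxyphenyl)tridecan-2-ol | COc1cc(OC)c(Br)c(C[C@@H](CCCCCCCCCCCOCc2ccccc2)O)c1
F4 | step 8 | (R)-3-(11-hydroxyundecyl)-6,8-dimethoxyisochroman-1-one | COc1cc(OC)c2c(c1)C[C@@H](CCCCCCCCCCCO)OC2=O
F5 | step 2 | [(tridec-12-en-1-yloxy)methyl]benzene | C=CCCCCCCCCCCCOCc1ccccc1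
F6 | step 2 | rac-2-[11-(benzyloxy)undecyl]oxirane | O1CC1CCCCCCCCCCCOCc2ccccc2
A1 | alternative 1 | 3,5-dimethoxy-2-(trimethylsilyl)phenyl trifluoromethanesulfonate | COc1cc(OC)c([Si](C)(C)C)c(OS(=O)(=O)C(F)(F)F)c1
A2 | alternative 1 | dimethyl malonate | COC(=O)CC(=O)OC
A3 | alternative 1 | methyl 2,4-dimethoxy-6-(2-methoxy-2-oxoethyl)benzoate | COC(=O)Cc1cc(OC)cc(OC)c1C(=O)OC
A4 | alternative 2 | (R)-6-[6,17-bis(tert-butyldimethylsilyloxy)-2,4-dioxoheptadecyl]-2,2-dimethyl-4H-1,3-dioxin-4-one | CC1(C)OC(=O)C=C(CC(=O)CC(=O)C[C@@H](CCCCCCCCCCCO[Si](C)(C)C(C)(C)C)O[Si](C)(C)C(C)(C)C)O1
A5 | alternative 2 | (R)-5-[2,13-bis(tert-butyldimethylsilyloxy)tridecyl]-7-hydroxy-2,2-dimethyl-4H-benzo[d][1,3]dioxin-4-one | CC1(C)OC(=O)c2c(C[C@@H](CCCCCCCCCCCO[Si](C)(C)C(C)(C)C)O[Si](C)(C)C(C)(C)C)cc(O)cc2O1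
A6 | alternative 3 | 2,4-dimethoxybenzoic acid | COc1ccc(C(=O)O)c(OC)c1
A7 | alternative 3 | dimethylsulfoxonium 13-(tert-butyldimethylsilyloxy)-2-oxotridecan-1-ylide | CS(C)(=O)=CC(=O)CCCCCCCCCCCO[Si](C)(C)C(C)(C)C
A8 | alternative 3 | 3-[11-(tert-butyldimethylsilyloxy)undecyl]-6,8-dimethoxy-1H-isochromen-1-one | COc1cc(OC)c2c(c1)C=C(CCCCCCCCCCCO[Si](C)(C)C(C)(C)C)OC2=O
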